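All runs come from a simulation for an exercise; noise was put on by code.

Late in the green flask the target lay near 10.4 % and the solid substrate near 79.2 %, both flat within a scatter of 0.5 percentage points, so I took the reaction to have stopped with solid to spare.

| flask | solid substrate | coupling partner | protic impurity | temperature | remark | time |
|---|---|---|---|---|---|---|
| green | 0.070 M | 0.091 M | 1.4 mM | 40 °C | the very flask that is asked about, followed so far |  |
| red | 0.070 M | 0.045 M | 1.4 mM | 35 °C | run made earlier |  |
| flask | 0.070 M | 0.0910 M | 1.40 mM | 40 °C |  | 8.0 d |

| run | time / d | target / % | solid substrate / % |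
|---|---|---|---|
| green | 0.333 | 8.6 | 80.8 |
| green | 1.04 | 10.2 | 79.2 |
| green | 1.67 | 11.2 | 78.2 |
| green | 3.00 | 11.1 | 78.2 |
| green | 4.00 | 9.9 | 78.3 |
| green | 5.00 | 10.1 | 78.4 |
| green | 6.00 | 10.4 | 79.2 |
| red | 0.417 | 4.8 | 84.1 |
| red | 1.25 | 6.3 | 81.3 |
| red | 2.50 | 6.1 | 81.5 |
| red | 3.00 | 6.2 | 81.3 |
| red | 5.00 | 6.6 | 81.8 |
| red | 6.00 | 6.8 | 81.5 |
| red | 8.00 | 5.9 | 81.7 |

(each reading ± 0.5 percentage points)

- Tuesday's: at 8.0 d raise the temperature by 25 K, then wait 2.5 d
- Thursday's: change nothing and wait 2.5 d more
- Sunday's: at 8.0 d add coupling partner, 100 % of the amount charged, then wait 2.5 d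

- additions leave the volume as it is
- at the start none of the solid substrate is in solution
- a reading or a percentage of target counts all its forms, free or not

1. target, in percent of the solid substrate first charged, at 8.0 d
2. which option adds most target ("none" when 2 percentage points or less is all one gets) (Tuesday's / Thursday's / Sunday's / none)
3. target present, in percent of the solid substrate first charged, after Thursday's
4. target present, in percent of the solid substrate first charged, after Sunday's

I froze what looked constant. I took the part missing from the green balance, 10.4 %, for dissolved substrate held steady by the solid, so that, once the solid had filled the solution from its empty start, coupling partner met a steady c(dissolved substrate) and had steady odds of becoming target. I therefore read the stop as the end of the coupling partner, the limiting reagent. The last green target reading gives 0.0800 for the partner share, the target formed per coupling partner charged while c(dissolved substrate) stays frozen, in effect a selectivity factor. The red flask, at 35 °C, reads higher, 0.0964. Tuesday's and Thursday's bring no new coupling partner, so I expected little from either and the plateau to stand at 8.0 d. Sunday's dose, multiplied by the share and added to that reading, gave me 20.8 %.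

The forecast said 10.4 % now, 10.4 % after Thursday's and 19.3 % after Sunday's, and chose Sunday's. Where I read an ended reagent, it wrote: “The plateau scales roughly with coupling partner concentration, which suggests an equilibrium with saturated substrate”. Its Sunday figure stood below mine.

The flask gave 10.4 % at 8.0 d, 10.4 % after Thursday's and 23.8 % after Sunday's. Sunday's was best, adding 13 points against 0.66 points for Tuesday's and 0 points for Thursday's. The forecast held.

    solid substrate ⇌ dissolved substrate, rate k1*(cs1 - [dissolved substrate]) while solid is left; crystals form when [dissolved substrate] > cs1 (solubility = 7.50 mM, k = 1.08 h⁻¹)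
    dissolved substrate + coupling partner → target (k = 3.62 M⁻¹ h⁻¹, Ea = 54.0 kJ mol⁻¹)
    coupling partner → side product (k = 0.211 h⁻¹, Ea = 92.0 kJ mol⁻¹)
    solid product ⇌ target, rate k4*(cs4 - [target]) while solid is left; crystals form when [target] > cs4 (solubility = 1.20 mM, k = 0.904 h⁻¹)
    coupling partner + protic impurity → quenched reagent (k = 70.0 M⁻¹ h⁻¹, Ea = 67.0 kJ mol⁻¹)
    target ⇌ isomer of the product (K = 0.440, k = 0.0378 h⁻¹, Ea = 93.0 kJ mol⁻¹, ΔH = −73.0 kJ mol⁻¹)
    (constants at 40 °C)

At 8.00 d the flask had 0 % of its coupling partner left and 10.7 % as dissolved substrate, with 78.1 % still solid. Sunday's dose showed a share of 0.103, above the 0.0802 that the first charge of this flask gave, and the flask stood above my 20.8 %. For the neighbour with 0.018 M of solid substrate and the same coupling partner, the green share gives 40.4 %. That flask held 40.6 % of target at 8.00 d, with 14.8 % still solid and 0 % of its coupling partner left.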